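The target is cut at the C3 ester into a (Z,Z)-diester side-chain acid and a 3,8,9-trioxygenated eremophilane core. Everything rests on making that core's carbon framework enzymatically: the decalin (ring A: C1–C5, C10; ring B: C5–C10) with its C4 methyl, quaternary C5 methyl and C7 isopropenyl group has exactly the skeleton and configuration of (+)-aristolochene. Aristolochene synthase converts achiral (2E,6E)-farnesyl diphosphate in one operation into this hydrocarbon, forming C6–C7, C5–C10 and the migrated C5–methyl bond, both rings and the C4/C5/C7 stereotriad. The C9=C10 olefin then gates C8, C9 and C10; C3 is oxygenated late and acylated.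

Key step: step 3

Remark: eremophilane numbering is used throughout; the hydroxylase of step 9 is assumed to be found in a screening panel of known cytochrome P450 BM3 variants, and the stated structures needed no correction.

Step 1
Reactants: 1 (2E,6E)-farnesol
Product: 2 (2E,6E)-farnesyl chloride
Conditions: NCS, Me2S, CH2Cl2, −40 → 0 °C
Reagents that add atoms: N-chlorosuccinimide, O=C1CCC(=O)N1Cl
Why: Corey–Kim chlorination converts the primary allylic alcohol through its alkoxysulfonium salt into the chloride by SN2 displacement, without allylic transposition or E/Z scrambling.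

Step 2
Reactants: 2 (2E,6E)-farnesyl chloride
Product: 3 (2E,6E)-farnesyl diphosphate (handled as its tris-ammonium salt)
Conditions: (n-Bu4N)3HP2O7, MeCN, rt; cation-exchange resin (NH4+ form), aq. NH4HCO3/i-PrOH
Reagents that add atoms: tris(tetrabutylammonium) hydrogen diphosphate, CCCC[N+](CCCC)(CCCC)CCCC.CCCC[N+](CCCC)(CCCC)CCCC.CCCC[N+](CCCC)(CCCC)CCCC.OP(=O)([O-])OP(=O)([O-])[O-]
Why: SN2 displacement of the primary allylic chloride by the diphosphate anion in acetonitrile is the standard entry to allylic diphosphates, and cation exchange gives the water-soluble salt the enzyme accepts.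

Step 3
Reactants: 3 (2E,6E)-farnesyl diphosphate
Product: 4 (+)-aristolochene, (4S,5R,7S)-eremophila-9,11-diene
Conditions: recombinant aristolochene synthase (Penicillium roqueforti enzyme, His-tagged, from Escherichia coli), MgCl2, Tris-HCl pH 7.5, pentane overlay, 25 °C
Reagents that add atoms: none
Why: Mg2+-triggered ionisation of the diphosphate gives the farnesyl cation, C6 attacks the distal trisubstituted olefin at C7 to close the ten-membered ring, loss of a C12 proton leaves the enzyme-bound germacrene A-type triene, and reprotonation at C1 triggers C5–C10 bond formation to the eudesmane cation, which undergoes a 1,2-hydride shift (C5 to C4), a 1,2-methyl shift (C10 to C5) and loss of H9. This is the native reaction of a class one terpene cyclase on its natural substrate (cation–olefin polycyclisation with Wagner–Meerwein shifts), so the closest known reaction type is the reaction itself. The first closure is a Markovnikov macrocyclisation giving the ten-membered carbocycle, and the C5–C10 bond is a transannular Markovnikov closure through a chair–chair fold that turns that macrocycle into the two six-membered rings A and B at once. C7 is set by the olefin face presented to C6 in the templated fold, C4 by the suprafacial hydride migration and C5 by the methyl migration on the opposite face, all dictated by the active-site contour because the substrate is achiral. The step needs exclusive deprotonation at C9 (not C1) and no water capture, which the dry active site with its positioned base secures; the substrate contributes only its all-E olefin geometry and spacing.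

Step 4
Reactants: 4 (+)-aristolochene
Product: 5 (4S,5R,7S)-eremophila-9,11-dien-8-one
Conditions: Rh2(cap)4 (dirhodium tetracaprolactamate, 1 mol%), t-BuOOH, K2CO3, CH2Cl2, rt
Reagents that add atoms: tert-butyl hydroperoxide, CC(C)(C)OO
Why: Allylic oxidation by tert-butylperoxyl radicals abstracts hydrogen at C8, the methylene next to the vinylic CH (the same preference as in the 7-oxidation of 5-ene steroids and the valencene-to-nootkatone oxidation), and the C8 peroxide collapses to the conjugated enone without touching a stereocentre.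

Step 5
Reactants: 5 (4S,5R,7S)-eremophila-9,11-dien-8-one
Product: 7 trimethyl[(4S,5R,7S,10S)-eremophila-8,11-dien-8-yloxy]silane, via lithium enolate 6 (not isolated)
Conditions: Li, NH3(l)/THF, t-BuOH (1 equiv), −78 °C; isoprene; NH3 off; TMSCl, Et3N, THF, −78 → 0 °C
Reagents that add atoms: chlorotrimethylsilane, C[Si](C)(C)Cl
Why: Dissolving-metal (Birch-type) conjugate reduction protonates C10 axially, anti to the C5 methyl, which sets the trans ring fusion, and leaves the regiospecific C8–C9 enolate that O-silylation traps before it can equilibrate toward C7; the isolated isopropenyl group is not reduced.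

Step 6
Reactants: 7 trimethyl[(4S,5R,7S,10S)-eremophila-8,11-dien-8-yloxy]silane
Product: 9 (4S,5R,7S,9S,10R)-9-hydroxyeremophil-11-en-8-one, via 9-trimethylsilyloxy ketone 8 (not isolated)
Conditions: mCPBA (1.0 equiv), NaHCO3, CH2Cl2, −20 °C; then citric acid, MeOH, 0 °C
Reagents that add atoms: 3-chloroperoxybenzoic acid, OOC(=O)c1cccc(Cl)c1
Why: In this Rubottom oxidation the peracid attacks the electron-rich silyl enol ether far faster than the 1,1-disubstituted olefin and from the face away from the axial C5 methyl (1,3 to C9), so the 9-oxygen ends equatorial and cis to H10, which is also the thermodynamically preferred configuration of this enolisable centre.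

Step 7
Reactants: 9 (4S,5R,7S,9S,10R)-9-hydroxyeremophil-11-en-8-one
Product: 10 (4S,5R,7S,8R,9S,10R)-eremophil-11-ene-8,9-diol
Conditions: LiBH(s-Bu)3 (lithium tri-sec-butylborohydride, 3 equiv), THF, −78 °C; then H2O
Reagents that add atoms: none
Why: The bulky trialkylborohydride approaches C8 along the equatorial trajectory, because the axial path past the axial hydrogens at C6 and C10 is too crowded for it, and so gives the axial 8-alcohol cis to the 9-hydroxyl, the outcome known for 2-substituted cyclohexanones.

Step 8
Reactants: 10 (4S,5R,7S,8R,9S,10R)-eremophil-11-ene-8,9-diol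
Product: 11 (4S,5R,7S,8R,9S,10R)-8,9-(isopropylidenedioxy)eremophil-11-ene
Conditions: Me2C(OMe)2, PPTS (cat.), CH2Cl2, rt
Reagents that add atoms: 2,2-dimethoxypropane, COC(C)(C)OC
Why: Acid-catalysed transketalisation closes the five-membered acetonide readily on the cis (axial–equatorial) diol, and pyridinium catalysis is too mild to hydrate or shift the isopropenyl olefin.

Step 9
Reactants: 11 (4S,5R,7S,8R,9S,10R)-8,9-(isopropylidenedioxy)eremophil-11-ene
Product: 12 (3R,4R,5R,7S,8R,9S,10R)-8,9-(isopropylidenedioxy)eremophil-11-en-3-ol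
Conditions: cytochrome P450 BM3 (CYP102A1) variant from a screening panel, NADP+ (cat.), Na2HPO3, phosphite dehydrogenase, catalase, KPi pH 8.0, 2% DMSO, air, 25 °C
Reagents that add atoms: dioxygen, O=O
Why: Cytochrome P450 C–H hydroxylation (hydrogen abstraction by the ferryl porphyrin radical cation, then oxygen rebound with retention) should oxidise the equatorial C3–H of ring A to the equatorial (3R) alcohol when the ketal end anchors away from the heme, a reaction type precedented for ring A methylenes of trans-decalin terpenoid lactones with variants of this enzyme and for C3 of 5-epi-aristolochene with its plant hydroxylase, although the site-selectivity on 11 is unproven.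

Step 10
Reactants: 13 (S)-pent-1-yn-3-ol
Product: 14 (S)-4-hydroxyhex-2-ynoic acid
Conditions: n-BuLi (2.1 equiv), THF, −78 → −20 °C; CO2; then aq. HCl
Reagents that add atoms: carbon dioxide, O=C=O
Why: Double deprotonation gives the alkoxide–acetylide dianion, whose carbon terminus is carboxylated by CO2 (acetylide carboxylation) without involving the carbinol stereocentre.

Step 11
Reactants: 14 (S)-4-hydroxyhex-2-ynoic acid
Product: 15 tert-butyl (S)-4-hydroxyhex-2-ynoate
Conditions: tert-butyl 2,2,2-trichloroacetimidate, CH2Cl2/cyclohexane, rt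
Reagents that add atoms: tert-butyl 2,2,2-trichloroacetimidate, CC(C)(C)OC(=N)C(Cl)(Cl)Cl
Why: The carboxylic acid itself protonates the imidate and is tert-butylated, whereas the propargylic alcohol does not react without an added Lewis acid, so the acid is masked selectively.

Step 12
Reactants: 15 tert-butyl (S)-4-hydroxyhex-2-ynoate; 16 hex-2-ynoic acid
Product: 17 tert-butyl (S)-4-(hex-2-ynoyloxy)hex-2-ynoate
Conditions: DIC, DMAP (cat.), CH2Cl2, 0 °C
Reagents that add atoms: none
Why: Steglich carbodiimide esterification acylates the secondary propargylic alcohol with retention, since the C–O bond at the stereocentre is not broken.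

Step 13
Reactants: 17 tert-butyl (S)-4-(hex-2-ynoyloxy)hex-2-ynoate
Product: 18 (S)-4-(hex-2-ynoyloxy)hex-2-ynoic acid
Conditions: TFA, CH2Cl2, 0 °C → rt
Reagents that add atoms: none
Why: Acidolysis of the tert-butyl ester through the tert-butyl cation frees the acid, while the secondary propargylic ester and both ynoates are stable to trifluoroacetic acid.

Step 14
Reactants: 12 (3R,4R,5R,7S,8R,9S,10R)-8,9-(isopropylidenedioxy)eremophil-11-en-3-ol; 18 (S)-4-(hex-2-ynoyloxy)hex-2-ynoic acid
Product: 19 (3R,4R,5R,7S,8R,9S,10R)-8,9-(isopropylidenedioxy)eremophil-11-en-3-yl (4S)-4-(hex-2-ynoyloxy)hex-2-ynoate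
Conditions: DIC, DMAP (cat.), CH2Cl2, −20 → 0 °C
Reagents that add atoms: none
Why: Steglich esterification of the equatorial C3 alcohol, the only free hydroxyl of 12, should proceed cleanly because an alkynoic acid has no olefin geometry to lose under DMAP catalysis, which is why the triple bonds are carried to this point.

Step 15
Reactants: 19 (3R,4R,5R,7S,8R,9S,10R)-8,9-(isopropylidenedioxy)eremophil-11-en-3-yl (4S)-4-(hex-2-ynoyloxy)hex-2-ynoate
Product: 20 (3R,4R,5R,7S,8R,9S,10R)-8,9-(isopropylidenedioxy)eremophil-11-en-3-yl (2Z,4S)-4-[(2Z)-hex-2-enoyloxy]hex-2-enoate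
Conditions: H2 (1 atm), Pd/CaCO3–Pb(OAc)2 (Lindlar catalyst), quinoline, EtOAc, rt
Reagents that add atoms: none
Why: Lindlar semi-hydrogenation adds H2 syn to each conjugated alkyne to give both (Z)-enoates, and the lead- and quinoline-poisoned palladium should not reduce the isopropenyl group or the product enoates at a comparable rate.

Step 16
Reactants: 20 (3R,4R,5R,7S,8R,9S,10R)-8,9-(isopropylidenedioxy)eremophil-11-en-3-yl (2Z,4S)-4-[(2Z)-hex-2-enoyloxy]hex-2-enoate
Product: 21 CNP0271544.1, (3R,4R,5R,7S,8R,9S,10R)-8,9-dihydroxyeremophil-11-en-3-yl (2Z,4S)-4-[(2Z)-hex-2-enoyloxy]hex-2-enoate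
Conditions: AcOH/H2O (4:1), 40 °C
Reagents that add atoms: none
Why: Mild aqueous acid hydrolyses the cis-fused dioxolane, while both esters, the (Z)-enoates and the isopropenyl group are stable to aqueous acetic acid at this temperature.

Compound list
1 | (2E,6E)-farnesol | CC(C)=CCC/C(C)=C/CC/C(C)=C/CO | starting material
2 | (2E,6E)-farnesyl chloride | CC(C)=CCC/C(C)=C/CC/C(C)=C/CCl | intermediate
3 | (2E,6E)-farnesyl diphosphate (handled as its tris-ammonium salt) | CC(C)=CCC/C(C)=C/CC/C(C)=C/COP(=O)(O)OP(=O)(O)O | intermediate
4 | (+)-aristolochene, (4S,5R,7S)-eremophila-9,11-diene | C=C(C)[C@@H]1C[C@]2(C)[C@@H](C)CCCC2=CC1 | intermediate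
5 | (4S,5R,7S)-eremophila-9,11-dien-8-one | C=C(C)[C@@H]1C[C@]2(C)[C@@H](C)CCCC2=CC1=O | intermediate
6 | lithium (4S,5R,7S,10S)-eremophila-8,11-dien-8-olate | C=C(C)[C@@H]1C[C@]2(C)[C@@H](C)CCC[C@H]2C=C1O[Li] | intermediate
7 | trimethyl[(4S,5R,7S,10S)-eremophila-8,11-dien-8-yloxy]silane | C=C(C)[C@@H]1C[C@]2(C)[C@@H](C)CCC[C@H]2C=C1O[Si](C)(C)C | intermediate
8 | (4S,5R,7S,9S,10R)-9-(trimethylsilyloxy)eremophil-11-en-8-one | C=C(C)[C@@H]1C[C@]2(C)[C@@H](C)CCC[C@H]2[C@H](O[Si](C)(C)C)C1=O | intermediate
9 | (4S,5R,7S,9S,10R)-9-hydroxyeremophil-11-en-8-one | C=C(C)[C@@H]1C[C@]2(C)[C@@H](C)CCC[C@H]2[C@H](O)C1=O | intermediate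
10 | (4S,5R,7S,8R,9S,10R)-eremophil-11-ene-8,9-diol | C=C(C)[C@@H]1C[C@]2(C)[C@@H](C)CCC[C@H]2[C@H](O)[C@@H]1O | intermediate
11 | (4S,5R,7S,8R,9S,10R)-8,9-(isopropylidenedioxy)eremophil-11-ene | C=C(C)[C@@H]1C[C@]2(C)[C@@H](C)CCC[C@H]2[C@@H]3OC(C)(C)O[C@H]13 | intermediate
12 | (3R,4R,5R,7S,8R,9S,10R)-8,9-(isopropylidenedioxy)eremophil-11-en-3-ol | C=C(C)[C@@H]1C[C@]2(C)[C@@H](C)[C@H](O)CC[C@H]2[C@@H]3OC(C)(C)O[C@H]13 | intermediate
13 | (S)-pent-1-yn-3-ol | CC[C@H](O)C#C | starting material
14 | (S)-4-hydroxyhex-2-ynoic acid | CC[C@H](O)C#CC(=O)O | intermediate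
15 | tert-butyl (S)-4-hydroxyhex-2-ynoate | CC[C@H](O)C#CC(=O)OC(C)(C)C | intermediate
16 | hex-2-ynoic acid | CCCC#CC(=O)O | starting material
17 | tert-butyl (S)-4-(hex-2-ynoyloxy)hex-2-ynoate | CC[C@H](OC(=O)C#CCCC)C#CC(=O)OC(C)(C)C | intermediate
18 | (S)-4-(hex-2-ynoyloxy)hex-2-ynoic acid | CC[C@H](OC(=O)C#CCCC)C#CC(=O)O | intermediate
19 | (3R,4R,5R,7S,8R,9S,10R)-8,9-(isopropylidenedioxy)eremophil-11-en-3-yl (4S)-4-(hex-2-ynoyloxy)hex-2-ynoate | C=C(C)[C@@H]1C[C@]2(C)[C@@H](C)[C@H](OC(=O)C#C[C@H](CC)OC(=O)C#CCCC)CC[C@H]2[C@@H]3OC(C)(C)O[C@H]13 | intermediate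
20 | (3R,4R,5R,7S,8R,9S,10R)-8,9-(isopropylidenedioxy)eremophil-11-en-3-yl (2Z,4S)-4-[(2Z)-hex-2-enoyloxy]hex-2-enoate | C=C(C)[C@@H]1C[C@]2(C)[C@@H](C)[C@H](OC(=O)/C=C\[C@H](CC)OC(=O)/C=C\CCC)CC[C@H]2[C@@H]3OC(C)(C)O[C@H]13 | intermediate
21 | CNP0271544.1, (3R,4R,5R,7S,8R,9S,10R)-8,9-dihydroxyeremophil-11-en-3-yl (2Z,4S)-4-[(2Z)-hex-2-enoyloxy]hex-2-enoate | C=C(C)[C@@H]1C[C@]2(C)[C@@H](C)[C@H](OC(=O)/C=C\[C@H](CC)OC(=O)/C=C\CCC)CC[C@H]2[C@H](O)[C@@H]1O | target

Total step count: 16. Longest linear sequence: 12 steps (steps 1–9 and 14–16, from farnesol); the side-chain branch has 4 steps (10–13) before the coupling.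

Steps most likely to fail

Step 9 (C3 hydroxylation). What may go wrong: hydrogen abstraction at other sites (C1, C2, the allylic C7 and C12/C13 hydrogens, or epoxidation of the isopropenyl olefin) or oxygen rebound to the axial face of C3, that is, loss of site and face control in an active site not evolved for 11. No purely chemical way to oxygenate C3 is offered, because ring A carries no handle. The fallback moves the oxygen to the flat enone and uses a pathway-type enzyme, then carries the free hydroxyl through the ring B sequence. It sets out from 5: whole-cell oxidation with yeast expressing an eremophilane C3 hydroxylase of the kind that serves the Penicillium roqueforti eremofortin pathway, which oxygenates C3 of this 9-en-8-one scaffold, should give (3R,4R,5R,7S)-3-hydroxyeremophila-9,11-dien-8-one F1. Li/NH3 reduction with excess lithium followed by TMSCl/Et3N should give the 3-silyl ether 8-silyl enol ether 3,8-bis(trimethylsilyloxy)eremophila-8,11-diene F2. Rubottom oxidation with mCPBA and methanolysis should give (3R,4R,5R,7S,9S,10R)-3,9-dihydroxyeremophil-11-en-8-one F3. LiBH(s-Bu)3 should then give (3R,4R,5R,7S,8R,9S,10R)-eremophil-11-ene-3,8,9-triol F4. Me2C(OMe)2/PPTS, which can ketalise only the cis-8,9-diol, comes back to the route at 12.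

Step 4 (allylic oxidation). What may go wrong: the peroxyl-radical chain does not stay at C8; hydrogen abstraction at C1 competes, and the product is oxidised further at its doubly activated C7–H. The fallback replaces the radical chain by a pericyclic oxygenation and sets out from 4. The Schenck ene reaction with singlet oxygen (O2, tetraphenylporphyrin, hν, CH2Cl2, 0 °C) attacks the trisubstituted C9=C10 bond much faster than the 1,1-disubstituted olefin, from the face opposite the C5 methyl, and should give the tertiary hydroperoxide 10-hydroperoxyeremophila-8,11-diene F5. Its allylic hydroperoxide rearrangement in CHCl3 at rt should give the secondary 8-hydroperoxyeremophila-9,11-diene F6. Ac2O/pyridine (Kornblum–DeLaMare-type dehydration) then comes back to the route at 5.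

Step 15 (double semi-hydrogenation). What may go wrong: over-reduction of one enoate, Z-to-E drift, or stalling after the first alkyne while two triple bonds are reduced on the fully assembled molecule. The fallback fixes the olefin geometry on the fragment before coupling and sets out from 17. Lindlar semi-hydrogenation should give tert-butyl (2Z,4S)-4-[(2Z)-hex-2-enoyloxy]hex-2-enoate F7, which can be separated from over-reduced material at a cheap stage. TFA should give (2Z,4S)-4-[(2Z)-hex-2-enoyloxy]hex-2-enoic acid F8, which cannot lactonise because its 4-oxygen is acylated. Yamaguchi esterification with 12 (2,4,6-trichlorobenzoyl chloride, Et3N, toluene; then 12 and substoichiometric DMAP at 0 °C to limit isomerisation) comes back to the route at 20.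

Further compounds
F1 | step 9 | (3R,4R,5R,7S)-3-hydroxyeremophila-9,11-dien-8-one | C=C(C)[C@@H]1C[C@]2(C)[C@@H](C)[C@H](O)CCC2=CC1=O
F2 | step 9 | 3,8-bis(trimethylsilyloxy)eremophila-8,11-diene (trans-fused, 3-oxygen equatorial) | C=C(C)[C@@H]1C[C@]2(C)[C@@H](C)[C@H](O[Si](C)(C)C)CC[C@H]2C=C1O[Si](C)(C)C
F3 | step 9 | (3R,4R,5R,7S,9S,10R)-3,9-dihydroxyeremophil-11-en-8-one | C=C(C)[C@@H]1C[C@]2(C)[C@@H](C)[C@H](O)CC[C@H]2[C@H](O)C1=O
F4 | step 9 | (3R,4R,5R,7S,8R,9S,10R)-eremophil-11-ene-3,8,9-triol | C=C(C)[C@@H]1C[C@]2(C)[C@@H](C)[C@H](O)CC[C@H]2[C@H](O)[C@@H]1O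
F5 | step 4 | 10-hydroperoxyeremophila-8,11-diene (hydroperoxy group anti to the C5 methyl) | C=C(C)[C@@H]1C[C@]2(C)[C@@H](C)CCC[C@@]2(OO)C=C1
F6 | step 4 | 8-hydroperoxyeremophila-9,11-diene (hydroperoxy group anti to the C5 methyl) | C=C(C)[C@@H]1C[C@]2(C)[C@@H](C)CCCC2=C[C@@H]1OO
F7 | step 15 | tert-butyl (2Z,4S)-4-[(2Z)-hex-2-enoyloxy]hex-2-enoate | CC(C)(C)OC(=O)/C=C\[C@H](CC)OC(=O)/C=C\CCC
F8 | step 15 | (2Z,4S)-4-[(2Z)-hex-2-enoyloxy]hex-2-enoic acid | OC(=O)/C=C\[C@H](CC)OC(=O)/C=C\CCC
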